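The numbers in the tables come from a simulation with made-up constants; the scatter is artificial.

A closed, stirred, isothermal vessel holds monomer Q and initiator Z. Q goes into chains G, and in the maple run the readings of G rise to 14 % and stand at 11 % at 20.0 min. You want the top for a new flask.

| flask | Q | Z | remark | time |
|---|---|---|---|---|
| maple | 0.095 M | 3.2 mM | run made earlier |  |
| cedar | 0.095 M | 7.2 mM | run made earlier |  |
| ash | 0.19 M | 4.8 mM | run made earlier |  |
| flask | 0.095 M | 4.8 mM |  | 30 min |

| run | time / min | G / % |
|---|---|---|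
| maple | 2.50 | 5 |
| maple | 3.00 | 6 |
| maple | 5.00 | 10 |
| maple | 6.00 | 9 |
| maple | 10.0 | 14 |
| maple | 12.0 | 13 |
| maple | 20.0 | 11 |
| cedar | 2.50 | 15 |
| cedar | 3.00 | 15 |
| cedar | 5.00 | 19 |
| cedar | 6.00 | 20 |
| cedar | 10.0 | 19 |
| cedar | 12.0 | 19 |
| cedar | 20.0 | 15 |
| ash | 2.50 | 9 |
| ash | 4.00 | 10 |
| ash | 6.00 | 10 |
| ash | 10.0 | 10 |
| ash | 20.0 | 9 |

(scatter of a reading: 1.5 percentage points)



- the moment within 30 min at which there is most G
- the amount of G, in percent of the Q charged, at that time

Let r, the initiator-to-monomer ratio, be Z charged over Q charged. Taking each top as a mean of the highest readings, with their scatter, you read 13.5 % for maple at r = 3.37 %, 19.2 % for cedar at 7.58 %, and 10.0 % for ash at 2.53 %. Maple and cedar share their Q, and between these two readings the top grows as r to the power 0.435, so you take 0.5 as a working value. Define the top number s, the top as a fraction of Q charged divided by the square root of r. The runs give 0.736, 0.699 and 0.629, and their mean is 0.688.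

The flask has r = 5.05 %, so my reckoning puts its top at 15.5 %, between 14.1 % and 16.5 % across the runs' span of s. Its r lies between maple's and cedar's, whose highest readings stand at 10.0 min and 6.00 min, so I expect its top between those times.

The forecast gave 16.5 % (14 % to 19.5 %) at 8.5 min (5.5 min to 12 min), adding “so the optimum is broad”.

The flask gives 15.8 % at 9.54 min.

    Q + Z → J + G (k = 0.180 M⁻¹ s⁻¹)
    G → D (k = 9.50 × 10⁻⁴ s⁻¹)
    2 Q → E (k = 0.0200 M⁻¹ s⁻¹)
    Q + J → G + J, rate k4*[J]*[Q] (k = 0.250 M⁻¹ s⁻¹)
    Q + G → X (k = 0.0230 M⁻¹ s⁻¹)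

The flask's own s is 0.702, inside the runs' span. Now charge the same Z with 0.038 M of Q. That neighbour has r = 12.6 %, higher than cedar's, so the mean s gives a top of 24.5 %. It reaches 23.3 %, lower than reckoned, which makes its own s 0.656. At 30.0 min that neighbour still holds 14.9 % of G.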